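**Plan**

- Retrosynthesis first masks O7–H as its methyl ether, then cuts the C5–O bond. The C5 hydroxyl is the only ring A substituent peri to the C4 carbonyl; without it ring A is a 2-methylresorcinol unit whose two oxygens (O1 and O7) both flank the methyl-bearing C8, so a 6-methyl isomer cannot form.
- Further cuts: the bond between the first and second carbons of the side chain (2-methyl group plus a C30 bromide), the O1–C2 bond of the pyranone ring, and the C2–C3 bond (Claisen condensation with ethyl acetate).
- Forward: ring A is bought as an acetophenone; O-methylation, Claisen condensation and cyclodehydration close the pyranone ring; the C30 chain is joined at the lateral carbon; the C4 carbonyl then directs oxidation of C5–H; the methyl ether is cleaved last.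
- Stereochemistry: the target has no stereocentre and no stereogenic double bond, so nothing has to be set.

Key step: step 5

Remark: 1-bromotriacontane is assumed to be purchasable as such; all other materials are common catalogue items.

**Route**

Step 1
Reactants: 1 2′,4′-dihydroxy-3′-methylacetophenone
Product: 2 2′-hydroxy-4′-methoxy-3′-methylacetophenone
Conditions: MeI (1.1 equiv), K2CO3 (1.1 equiv), acetone, reflux
Reagents that add atoms: iodomethane, CI
Why: Williamson etherification; the 4′-hydroxyl, para to the acetyl group and not hydrogen-bonded, is the more acidic and more nucleophilic phenol, while the 2′-hydroxyl is held in a chelate with the ketone, so one equivalent of base and MeI should methylate O4′ only.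

Step 2
Reactants: 2 2′-hydroxy-4′-methoxy-3′-methylacetophenone; 3 ethyl acetate (excess)
Product: 4 1-(2-hydroxy-4-methoxy-3-methylphenyl)butane-1,3-dione
Conditions: NaH (4 equiv), THF, reflux; then aq. HCl, 0 °C
Reagents that add atoms: none
Why: Crossed Claisen condensation; excess NaH forms the phenoxide–enolate of 2, which is C-acylated by ethyl acetate, and irreversible deprotonation of the 1,3-diketone drives the equilibrium (4 is drawn as the diketone and should exist partly as enol and cyclic hemiketal).

Step 3
Reactants: 4 1-(2-hydroxy-4-methoxy-3-methylphenyl)butane-1,3-dione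
Product: 5 7-methoxy-2,8-dimethyl-4H-chromen-4-one
Conditions: conc. H2SO4 (cat.), AcOH, 100 °C
Reagents that add atoms: none
Why: Acid-catalysed cyclodehydration of an o-hydroxyaryl 1,3-diketone (classical 2-methylchromone synthesis); the only phenol oxygen ortho to the acyl group is the one next to the ring methyl, so addition to the distal ketone and loss of water can give only the 8-methyl chromone.

Step 4
Reactants: 5 7-methoxy-2,8-dimethyl-4H-chromen-4-one (1.2 equiv); 6 1-bromotriacontane
Product: 7 2-hentriacontyl-7-methoxy-8-methyl-4H-chromen-4-one
Conditions: LiN(i-Pr)2 (1.2 equiv), THF, −78 °C; then 6 in THF/DMPU, −78 °C → rt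
Reagents that add atoms: none
Why: Lateral (vinylogous) metalation–alkylation of a 2-methyl-4-pyranone; the amide base removes a proton from the C2 methyl group to give the extended enolate delocalised onto the C4 oxygen, which displaces bromide from the primary C30 halide in an SN2 reaction at the exocyclic carbon, DMPU and warming offsetting the low solubility of 6.

Step 5
Reactants: 7 2-hentriacontyl-7-methoxy-8-methyl-4H-chromen-4-one
Product: 9 2-hentriacontyl-5-hydroxy-7-methoxy-8-methyl-4H-chromen-4-one, via C5 trifluoroacetate ester 8 (not isolated)
Conditions: [Ru(p-cymene)Cl2]2 (5 mol %), PhI(OCOCF3)2 (1.5–2 equiv, added in portions), CF3CO2H/(CF3CO)2O, ClCH2CH2Cl co-solvent, 50–80 °C; then aq. NaHCO3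
Reagents that add atoms: [bis(trifluoroacetoxy)iodo]benzene, O=C(OI(OC(=O)C(F)(F)F)c1ccccc1)C(F)(F)F; trifluoroacetic acid, OC(=O)C(F)(F)F (its carboxylate exchanges with that of the oxidant, so either may supply the C5 oxygen)
Why: The C4 carbonyl oxygen binds the cationic divalent ruthenium trifluoroacetate generated from [Ru(p-cymene)Cl2]2 in CF3CO2H, and carboxylate-assisted metalation of the peri C5–H gives a five-membered ruthenacycle (Ru, O, C4, C4a, C5); PhI(OCOCF3)2 then oxidises the metal to tetravalent ruthenium and C–O reductive elimination delivers the aryl trifluoroacetate 8, which aqueous work-up hydrolyses to the chelated phenol 9. The closest known reaction type is the ketone-directed ruthenium-catalysed ortho C–H hydroxylation of aryl ketones with trivalent iodine oxidants, which has been applied to C5 of chromones and flavones. No ring of the product is closed (the metallacycle is transient) and no stereocentre is formed. The step needs site selectivity among C5–H, C6–H and C3–H: only C5–H can reach the carbonyl-bound metal through a five-membered chelate, C6–H lies out of reach, C3–H would require a four-membered metallacycle and C8 carries the methyl group. Undirected oxidation of ring A by the trivalent iodine reagent should be held back because the chromone is protonated and electron-poor in CF3CO2H, the oxidant is added in portions at the lowest workable temperature, and (CF3CO)2O keeps the new oxygen masked as an electron-poor ester until work-up, so the phenol is not oxidised further.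

Step 6
Reactants: 9 2-hentriacontyl-5-hydroxy-7-methoxy-8-methyl-4H-chromen-4-one
Product: 10 2-hentriacontyl-5,7-dihydroxy-8-methyl-4H-chromen-4-one (CNP0154031.0)
Conditions: BBr3 (4 equiv), CH2Cl2, −78 °C → rt; then MeOH, H2O
Reagents that add atoms: none
Why: Lewis-acid ether cleavage; boron binds the 7-methoxy oxygen and bromide attacks the methyl carbon (SN2), the excess reagent covering the boron held by the 5-hydroxy-4-keto chelate, while the chromone core and the alkane chain are inert.

**Compound list**

1 | 2′,4′-dihydroxy-3′-methylacetophenone | CC(=O)c1ccc(O)c(C)c1O | starting material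
2 | 2′-hydroxy-4′-methoxy-3′-methylacetophenone | CC(=O)c1ccc(OC)c(C)c1O | intermediate
3 | ethyl acetate | CCOC(C)=O | starting material
4 | 1-(2-hydroxy-4-methoxy-3-methylphenyl)butane-1,3-dione | CC(=O)CC(=O)c1ccc(OC)c(C)c1O | intermediate
5 | 7-methoxy-2,8-dimethyl-4H-chromen-4-one | Cc1cc(=O)c2ccc(OC)c(C)c2o1 | intermediate
6 | 1-bromotriacontane | CCCCCCCCCCCCCCCCCCCCCCCCCCCCCCBr | starting material
7 | 2-hentriacontyl-7-methoxy-8-methyl-4H-chromen-4-one | CCCCCCCCCCCCCCCCCCCCCCCCCCCCCCCc1cc(=O)c2ccc(OC)c(C)c2o1 | intermediate
8 | 2-hentriacontyl-7-methoxy-8-methyl-4-oxo-4H-chromen-5-yl trifluoroacetate | CCCCCCCCCCCCCCCCCCCCCCCCCCCCCCCc1cc(=O)c2c(OC(=O)C(F)(F)F)cc(OC)c(C)c2o1 | intermediate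
9 | 2-hentriacontyl-5-hydroxy-7-methoxy-8-methyl-4H-chromen-4-one | CCCCCCCCCCCCCCCCCCCCCCCCCCCCCCCc1cc(=O)c2c(O)cc(OC)c(C)c2o1 | intermediate
10 | 2-hentriacontyl-5,7-dihydroxy-8-methyl-4H-chromen-4-one (CNP0154031.0) | CCCCCCCCCCCCCCCCCCCCCCCCCCCCCCCc1cc(=O)c2c(O)cc(O)c(C)c2o1 | target

**Count**

Total steps: 6. Longest linear sequence: 6 steps (1 → 10).

**Steps most likely to fail**

Step 5. The waxy substrate may dissolve poorly in the acid medium, so that cyclometalation is slow and undirected single-electron oxidation of the alkoxy-substituted ring A by the trivalent iodine reagent, or loss of the catalyst, overtakes the directed pathway. The fallback sets out from 5 and installs the C5 oxygen before the chain. The same ruthenium-catalysed hydroxylation is run on 5, which dissolves freely in CF3CO2H. It should form 7-methoxy-2,8-dimethyl-4-oxo-4H-chromen-5-yl trifluoroacetate F1 in the flask and, after aqueous work-up, 5-hydroxy-7-methoxy-2,8-dimethyl-4H-chromen-4-one F2. O-Methylation of the chelated phenol (MeI, K2CO3, DMF, 60 °C) gives 5,7-dimethoxy-2,8-dimethyl-4H-chromen-4-one F3. Lateral lithiation with LiN(i-Pr)2 and alkylation with 6, as in step 4, gives 2-hentriacontyl-5,7-dimethoxy-8-methyl-4H-chromen-4-one F4. BBr3 in CH2Cl2 then removes both methyl ethers, and the fallback comes back to the route at 10.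

Step 4. Slow substitution on the sparingly soluble C30 bromide may let the extended enolate of 5 be consumed by proton transfer to product and by conjugate self-addition to unreacted chromone as the mixture warms. The fallback sets out from 4 and joins the chain before the pyranone ring exists. LiN(i-Pr)2 (3.3 equiv, THF, −78 → 0 °C) converts 4 into its phenoxide–diketone dianion, whose terminal carbanion is far more nucleophilic than the chromone enolate. Alkylation with 6 at the methyl terminus should give 1-(2-hydroxy-4-methoxy-3-methylphenyl)tetratriacontane-1,3-dione F5. Acid cyclodehydration under the conditions of step 3 then closes the ring, and the fallback comes back to the route at 7.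

Step 6. Ether cleavage may stall because the boron reagent is tied up by the 5-hydroxy-4-keto chelate and O7 is a poorly basic vinylogous ester oxygen; forcing the reaction risks ring bromination and decomposition. The fallback sets out from 7 and changes the O7 protecting group before C5 is oxidised. BBr3 in CH2Cl2 cleaves the ether of 7, where no chelate competes, to give 2-hentriacontyl-7-hydroxy-8-methyl-4H-chromen-4-one F6. Ac2O in pyridine gives 2-hentriacontyl-8-methyl-4-oxo-4H-chromen-7-yl acetate F7. The C5–H hydroxylation under the conditions of step 5 should then form 7-acetoxy-2-hentriacontyl-8-methyl-4-oxo-4H-chromen-5-yl trifluoroacetate F8 in the flask. K2CO3 in MeOH cleaves both esters, and the fallback comes back to the route at 10.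

**Further compounds**

F1 | step 5 | 7-methoxy-2,8-dimethyl-4-oxo-4H-chromen-5-yl trifluoroacetate | Cc1cc(=O)c2c(OC(=O)C(F)(F)F)cc(OC)c(C)c2o1
F2 | step 5 | 5-hydroxy-7-methoxy-2,8-dimethyl-4H-chromen-4-one | Cc1cc(=O)c2c(O)cc(OC)c(C)c2o1
F3 | step 5 | 5,7-dimethoxy-2,8-dimethyl-4H-chromen-4-one | Cc1cc(=O)c2c(OC)cc(OC)c(C)c2o1
F4 | step 5 | 2-hentriacontyl-5,7-dimethoxy-8-methyl-4H-chromen-4-one | CCCCCCCCCCCCCCCCCCCCCCCCCCCCCCCc1cc(=O)c2c(OC)cc(OC)c(C)c2o1
F5 | step 4 | 1-(2-hydroxy-4-methoxy-3-methylphenyl)tetratriacontane-1,3-dione | CCCCCCCCCCCCCCCCCCCCCCCCCCCCCCCC(=O)CC(=O)c1ccc(OC)c(C)c1O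
F6 | step 6 | 2-hentriacontyl-7-hydroxy-8-methyl-4H-chromen-4-one | CCCCCCCCCCCCCCCCCCCCCCCCCCCCCCCc1cc(=O)c2ccc(O)c(C)c2o1
F7 | step 6 | 2-hentriacontyl-8-methyl-4-oxo-4H-chromen-7-yl acetate | CCCCCCCCCCCCCCCCCCCCCCCCCCCCCCCc1cc(=O)c2ccc(OC(C)=O)c(C)c2o1
F8 | step 6 | 7-acetoxy-2-hentriacontyl-8-methyl-4-oxo-4H-chromen-5-yl trifluoroacetate | CCCCCCCCCCCCCCCCCCCCCCCCCCCCCCCc1cc(=O)c2c(OC(=O)C(F)(F)F)cc(OC(C)=O)c(C)c2o1
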